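**Assumption and convention (one line):** (R)-(−)-linalool of ≥95 % ee is taken as commercial (minor-enantiomer material leaves as a separable diastereomer after step 2); atom labels C1–C15 are germacrane positions of the target (C1, C4 = oxolane carbons; C5=C6 = enol-lactone alkene; C8 = methacrylate carbinol; C10 = tertiary carbinol; C12 = lactone C=O; C13 = CH2OAc).

## Retrosynthetic overview

1. Target ⇒ triol lactone 31 (C13 acetate and C8 methacrylate put on last) ⇒ silyl-protected macrocycle 30.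
2. Ten-membered ring (formed last): intramolecular Wittig olefination making C5=C6 from a C6 butenolide phosphorane and the C5 aldehyde; the bridged ring dictates the alkene geometry.
3. Butenolide ring: silyl-directed singlet-oxygen oxidation of a 2-silylfuran; C8 (S) from CBS reduction, C10 (R) from chelation-controlled MeMgBr addition.
4. Key C8–C9 bond: intermolecular aldol addition of the lithium enolate of methyl ketone 5 (fragment A) to furan aldehyde 13 (fragment B).
5. Fragment A from (R)-linalool (oxolane ring formed first, by Sharpless epoxidation/5-exo cyclisation); fragment B from dimethyl furan-3,4-dicarboxylate. Ring order: oxolane → butenolide (from the bought furan) → ten-membered carbocycle.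

## Route

Step 1
Reactants: 1 (R)-(−)-linalool
Product: 2 (2E,6R)-2,6-dimethylocta-2,7-diene-1,6-diol ((E)-8-hydroxylinalool)
Conditions: SeO2 (0.3 equiv), t-BuOOH (2 equiv), CH2Cl2, 0 °C to rt
Reagents that add atoms: tert-butyl hydroperoxide CC(C)(C)OO
Why: Selenium dioxide allylic oxidation (ene reaction then [2,3]-sigmatropic shift) hydroxylates only the (E)-methyl group of the trisubstituted alkene, giving the allylic alcohol that directs step 2 while the linalool-derived C4 centre is untouched.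

Step 2
Reactants: 2 (E)-8-hydroxylinalool
Product: 4 (2R)-2-[(2S,5R)-5-ethenyl-5-methyloxolan-2-yl]propane-1,2-diol, via epoxy alcohol 3 (not isolated)
Conditions: Ti(OiPr)4 (10 mol %), D-(−)-diethyl tartrate (12 mol %), t-BuOOH, 4 Å molecular sieves (Na12[(AlO2)12(SiO2)12]), CH2Cl2, −20 °C; then (1S)-(+)-camphor-10-sulfonic acid (5 mol %), CH2Cl2, 0 °C
Reagents that add atoms: tert-butyl hydroperoxide CC(C)(C)OO
Why: Sharpless asymmetric epoxidation with D-(−)-diethyl tartrate gives the (2R,3R)-epoxy alcohol by reagent control (the tertiary vinyl carbinol is inert), and acid-promoted 5-exo epoxide opening by the C4 hydroxyl at C1 with inversion forms the cis-2,5-disubstituted oxolane and sets C1 as S.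

Step 3
Reactants: 4 oxolane diol
Product: 5 1-[(2S,5R)-5-ethenyl-5-methyloxolan-2-yl]ethan-1-one (fragment A)
Conditions: NaIO4, THF/H2O (pH 7 phosphate buffer), 0 °C
Reagents that add atoms: none
Why: Periodate glycol cleavage (Malaprade reaction) of the tertiary/primary 1,2-diol unmasks the methyl ketone under neutral conditions, so the enolisable C1 centre is not epimerised.

Step 4
Reactants: 6 dimethyl furan-3,4-dicarboxylate
Product: 7 furan-3,4-diyldimethanol
Conditions: LiAlH4, THF, 0 °C to rt; then Na2SO4·10H2O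
Reagents that add atoms: none
Why: Exhaustive hydride reduction of both esters gives the symmetrical diol.

Step 5
Reactants: 7 furan-3,4-diyldimethanol
Product: 8 3,4-bis{[(triethylsilyl)oxy]methyl}furan
Conditions: Et3SiCl (2.2 equiv), imidazole, CH2Cl2, 0 °C to rt
Reagents that add atoms: chlorotriethylsilane CC[Si](Cl)(CC)CC
Why: Standard silylation of both primary alcohols installs the migrating groups needed in step 6.

Step 6
Reactants: 8 bis(triethylsilyl) ether
Product: 10 [2-(triethylsilyl)-4-{[(triethylsilyl)oxy]methyl}furan-3-yl]methanol, via 2-lithiofuran 9 (not isolated)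
Conditions: n-BuLi (1.1 equiv), HMPA, THF, −78 to 0 °C; then H2O
Reagents that add atoms: none
Why: Oxygen-directed α-lithiation of the furan followed by retro-[1,4]-Brook rearrangement (O-to-C silyl shift) desymmetrises the furan in one operation, placing the C-silyl group at C12 next to the freed C13 alcohol.

Step 7
Reactants: 10 C-silyl furan alcohol
Product: 11 tert-butyl(dimethyl){[2-(triethylsilyl)-4-{[(triethylsilyl)oxy]methyl}furan-3-yl]methoxy}silane
Conditions: t-BuMe2SiCl, imidazole, DMF, rt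
Reagents that add atoms: tert-butyl(chloro)dimethylsilane CC(C)(C)[Si](C)(C)Cl
Why: Silylation of the freed C13 alcohol with a more robust group differentiates it from the C8 arm.

Step 8
Reactants: 11 mixed silyl ether
Product: 12 [4-({[tert-butyl(dimethyl)silyl]oxy}methyl)-5-(triethylsilyl)furan-3-yl]methanol
Conditions: pyridinium p-toluenesulfonate (10 mol %), MeOH, 0 °C
Reagents that add atoms: none
Why: Acid-catalysed methanolysis removes the primary triethylsilyl ether far faster than the tert-butyldimethylsilyl ether and leaves the furyl C–Si bond intact.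

Step 9
Reactants: 12 furylmethanol
Product: 13 4-({[tert-butyl(dimethyl)silyl]oxy}methyl)-5-(triethylsilyl)furan-3-carbaldehyde (fragment B)
Conditions: MnO2, CH2Cl2, rt
Reagents that add atoms: none
Why: MnO2 oxidation of the benzylic-type furylmethanol stops cleanly at the non-enolisable aldehyde.

Step 10
Reactants: 5 methyl ketone (fragment A); 13 furan aldehyde (fragment B)
Product: 15 C8-hydroxy C10-ketone aldol adduct (both C8 epimers), via lithium enolate 14 (not isolated)
Conditions: LiN(i-Pr)2 (1.05 equiv), THF, −78 °C; then 13, −78 °C; AcOH, −78 °C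
Reagents that add atoms: none
Why: Directed (crossed) aldol addition of the kinetic lithium enolate of the methyl ketone to the non-enolisable aldehyde forms the C8–C9 bond that joins fragments A and B; the C8 carbinol forms as both epimers, which converge in step 14 and are set in step 16.

Step 11
Reactants: 15 aldol adduct
Product: 16 C8 triethylsilyl ether of the aldol adduct (both C8 epimers)
Conditions: Et3SiOTf, 2,6-lutidine, CH2Cl2, −78 °C
Reagents that add atoms: triethylsilyl trifluoromethanesulfonate CC[Si](CC)(CC)OS(=O)(=O)C(F)(F)F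
Why: Silylation of the aldol hydroxyl blocks retro-aldol cleavage and competing β-alkoxide chelation before the Grignard addition.

Step 12
Reactants: 16 silylated aldol ketone
Product: 17 (10R) tertiary alcohol with C8 triethylsilyl ether (both C8 epimers)
Conditions: MeMgBr (3 equiv), Et2O/CH2Cl2, −78 °C; aq NH4Cl
Reagents that add atoms: methylmagnesium bromide C[Mg]Br
Why: Chelation-controlled Grignard addition (Cram chelate model) in which magnesium bridges the ketone and oxolane oxygens and methyl adds to the carbonyl face on the side of H-1, away from ring carbon C2, setting C10 as R.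

Step 13
Reactants: 17 tertiary alcohol
Product: 18 C8,C10-diol (both C8 epimers)
Conditions: HF·pyridine, pyridine, THF, 0 °C
Reagents that add atoms: none
Why: Buffered HF·pyridine cleaves the secondary triethylsilyl ether selectively over the primary tert-butyldimethylsilyl ether and the furyl C–Si bond.

Step 14
Reactants: 18 diol
Product: 19 (3R)-3-hydroxy furyl ketone (C8 ketone, single compound)
Conditions: Dess–Martin periodinane, CH2Cl2, rt
Reagents that add atoms: none
Why: Dess–Martin oxidation converts both C8 epimers into one β-hydroxy ketone, and the tertiary C10 alcohol cannot be oxidised.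

Step 15
Reactants: 19 β-hydroxy ketone
Product: 20 C10 trimethylsilyl ether of the C8 ketone
Conditions: 1-(trimethylsilyl)imidazole, CH2Cl2, rt
Reagents that add atoms: 1-(trimethylsilyl)imidazole C[Si](C)(C)n1ccnc1
Why: Silylation of the tertiary alcohol with a powerful, non-enolising silyl donor prevents retro-aldol cleavage and hydroxyl participation in later steps.

Step 16
Reactants: 20 silyloxy ketone
Product: 21 (8S) alcohol with C10 trimethylsilyl ether
Conditions: (3aR)-1-methyl-3,3-diphenyltetrahydro-1H,3H-pyrrolo[1,2-c][1,3,2]oxazaborole ((R)-Me-CBS, 0.5 equiv), catecholborane (2 equiv), toluene, −78 to −40 °C; then H2O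
Reagents that add atoms: none
Why: Corey–Bakshi–Shibata reduction in which the (R)-oxazaborolidine delivers hydride to the furyl ketone with the furyl group as the large substituent, setting C8 as S, while catecholborane at low temperature leaves the vinyl group alone.

Step 17
Reactants: 21 (8S) alcohol
Product: 22 C8 triethylsilyl, C10 trimethylsilyl, C13 tert-butyldimethylsilyl protected 2-silylfuran
Conditions: Et3SiOTf, 2,6-lutidine, CH2Cl2, −78 °C
Reagents that add atoms: triethylsilyl trifluoromethanesulfonate CC[Si](CC)(CC)OS(=O)(=O)C(F)(F)F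
Why: Silyl protection of the C8 alcohol keeps it inert through furan oxidation and ring closure and allows mild release at the end.

Step 18
Reactants: 22 protected 2-silylfuran
Product: 25 C6-hydroxybutenolide (both C6 epimers), via furan endoperoxide 23 (not isolated), via silyl ester 24 (not isolated)
Conditions: O2, visible light, 5,10,15,20-tetraphenylporphyrin (1 mol %), CH2Cl2, −78 °C; then rt, H2O
Reagents that add atoms: dioxygen O=O
Why: [4+2] Cycloaddition of singlet oxygen to the furan gives the endoperoxide, whose C12 silyl group shifts to the peroxide oxygen so that C12 becomes the lactone carbonyl and C6 the hemiacetal carbon (silyl-directed furan photooxygenation); the C6 epimer mixture is irrelevant because C6 becomes sp2.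

Step 19
Reactants: 25 hydroxybutenolide
Product: 26 C5 aldehyde of the hydroxybutenolide (both C6 epimers)
Conditions: O3, CH2Cl2, −78 °C; then Me2S, −78 °C to rt
Reagents that add atoms: ozone [O-][O+]=O
Why: Ozonolysis cleaves the monosubstituted vinyl group much faster than the electron-poor tetrasubstituted butenolide alkene, giving the non-enolisable C5 aldehyde.

Step 20
Reactants: 26 hydroxybutenolide aldehyde
Product: 30 (1S,4R,5E,8S,10R)-13-[tert-butyl(dimethyl)silyloxy]-1,4-epoxy-8-(triethylsilyloxy)-10-(trimethylsilyloxy)germacra-5,7(11)-dien-12,6-olide, via chlorobutenolide 27 (not isolated), via phosphonium chloride 28 (not isolated), via phosphorus ylide 29 (not isolated)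
Conditions: 1-chloro-N,N,2-trimethylprop-1-en-1-amine, CH2Cl2, 0 °C; PPh3, MeCN, rt; then slow addition to Et3N, toluene (0.001 M), 60 °C
Reagents that add atoms: none
Why: The hemiacetal hydroxyl is exchanged for chloride and then triphenylphosphine, and the stabilised butenolide ylide closes the ten-membered ring by intramolecular Wittig olefination with the C5 aldehyde, where only the alkene with C4 and C7 cis (5E) fits the bridged ring.

Step 21
Reactants: 30 protected macrocycle
Product: 31 (1S,4R,5E,8S,10R)-1,4-epoxy-8,10,13-trihydroxygermacra-5,7(11)-dien-12,6-olide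
Conditions: HF·pyridine, pyridine, THF, 0 °C to rt
Reagents that add atoms: none
Why: Fluoride-mediated global desilylation removes all three silyl ethers without touching the enol lactone.

Step 22
Reactants: 31 triol lactone
Product: 32 (1S,4R,5E,8S,10R)-13-acetoxy-1,4-epoxy-8,10-dihydroxygermacra-5,7(11)-dien-12,6-olide
Conditions: AcCl (1.05 equiv), 2,4,6-collidine, CH2Cl2, −78 °C
Reagents that add atoms: acetyl chloride CC(Cl)=O
Why: Kinetically selective acetylation, because the primary C13 alcohol reacts far faster than the hindered secondary C8 and tertiary C10 alcohols at −78 °C.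

Step 23
Reactants: 32 13-acetate diol
Product: 33 CNP0516045.1, (1S,4R,5E,8S,10R)-13-acetoxy-1,4-epoxy-10-hydroxy-8-(2-methylprop-2-enoyloxy)germacra-5,7(11)-dien-12,6-olide
Conditions: methacrylic anhydride, Et3N, 4-(dimethylamino)pyridine (10 mol %), CH2Cl2, 0 °C to rt
Reagents that add atoms: methacrylic anhydride C=C(C)C(=O)OC(=O)C(C)=C
Why: Nucleophile-catalysed acyl transfer (Steglich-type acylation) esterifies the secondary C8 alcohol while the tertiary C10 alcohol is unreactive, giving the target.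

## Compound list

1 | (R)-(−)-linalool, (3R)-3,7-dimethylocta-1,6-dien-3-ol | CC(C)=CCC[C@@](C)(O)C=C | starting material
2 | (2E,6R)-2,6-dimethylocta-2,7-diene-1,6-diol | OC/C(C)=C/CC[C@@](C)(O)C=C | intermediate
3 | (3R)-5-[(2R,3R)-3-(hydroxymethyl)-3-methyloxiran-2-yl]-3-methylpent-1-en-3-ol | OC[C@@]1(C)O[C@@H]1CC[C@@](C)(O)C=C | intermediate
4 | (2R)-2-[(2S,5R)-5-ethenyl-5-methyloxolan-2-yl]propane-1,2-diol | OC[C@@](C)(O)[C@@H]1CC[C@](C)(C=C)O1 | intermediate
5 | 1-[(2S,5R)-5-ethenyl-5-methyloxolan-2-yl]ethan-1-one (fragment A) | CC(=O)[C@@H]1CC[C@](C)(C=C)O1 | intermediate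
6 | dimethyl furan-3,4-dicarboxylate | COC(=O)c1cocc1C(=O)OC | starting material
7 | furan-3,4-diyldimethanol | OCc1cocc1CO | intermediate
8 | 3,4-bis{[(triethylsilyl)oxy]methyl}furan | CC[Si](CC)(CC)OCc1cocc1CO[Si](CC)(CC)CC | intermediate
9 | 2-lithio-3,4-bis{[(triethylsilyl)oxy]methyl}furan | CC[Si](CC)(CC)OCc1coc([Li])c1CO[Si](CC)(CC)CC | intermediate
10 | [2-(triethylsilyl)-4-{[(triethylsilyl)oxy]methyl}furan-3-yl]methanol | OCc1c(CO[Si](CC)(CC)CC)coc1[Si](CC)(CC)CC | intermediate
11 | tert-butyl(dimethyl){[2-(triethylsilyl)-4-{[(triethylsilyl)oxy]methyl}furan-3-yl]methoxy}silane | CC(C)(C)[Si](C)(C)OCc1c(CO[Si](CC)(CC)CC)coc1[Si](CC)(CC)CC | intermediate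
12 | [4-({[tert-butyl(dimethyl)silyl]oxy}methyl)-5-(triethylsilyl)furan-3-yl]methanol | CC(C)(C)[Si](C)(C)OCc1c(CO)coc1[Si](CC)(CC)CC | intermediate
13 | 4-({[tert-butyl(dimethyl)silyl]oxy}methyl)-5-(triethylsilyl)furan-3-carbaldehyde (fragment B) | CC(C)(C)[Si](C)(C)OCc1c(C=O)coc1[Si](CC)(CC)CC | intermediate
14 | lithium 1-[(2S,5R)-5-ethenyl-5-methyloxolan-2-yl]ethen-1-olate (kinetic enolate of 5) | [Li]OC(=C)[C@@H]1CC[C@](C)(C=C)O1 | intermediate
15 | 3-[4-({[tert-butyl(dimethyl)silyl]oxy}methyl)-5-(triethylsilyl)furan-3-yl]-1-[(2S,5R)-5-ethenyl-5-methyloxolan-2-yl]-3-hydroxypropan-1-one (both epimers at carbinol C8) | O=C(CC(O)c1coc([Si](CC)(CC)CC)c1CO[Si](C)(C)C(C)(C)C)[C@@H]2CC[C@](C)(C=C)O2 | intermediate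
16 | 3-[4-({[tert-butyl(dimethyl)silyl]oxy}methyl)-5-(triethylsilyl)furan-3-yl]-1-[(2S,5R)-5-ethenyl-5-methyloxolan-2-yl]-3-[(triethylsilyl)oxy]propan-1-one (both C8 epimers) | O=C(CC(O[Si](CC)(CC)CC)c1coc([Si](CC)(CC)CC)c1CO[Si](C)(C)C(C)(C)C)[C@@H]2CC[C@](C)(C=C)O2 | intermediate
17 | (2R)-4-[4-({[tert-butyl(dimethyl)silyl]oxy}methyl)-5-(triethylsilyl)furan-3-yl]-2-[(2S,5R)-5-ethenyl-5-methyloxolan-2-yl]-4-[(triethylsilyl)oxy]butan-2-ol (both C8 epimers) | CC[Si](CC)(CC)OC(c1coc([Si](CC)(CC)CC)c1CO[Si](C)(C)C(C)(C)C)C[C@@](C)(O)[C@@H]2CC[C@](C)(C=C)O2 | intermediate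
18 | (3R)-1-[4-({[tert-butyl(dimethyl)silyl]oxy}methyl)-5-(triethylsilyl)furan-3-yl]-3-[(2S,5R)-5-ethenyl-5-methyloxolan-2-yl]butane-1,3-diol (both C8 epimers) | OC(c1coc([Si](CC)(CC)CC)c1CO[Si](C)(C)C(C)(C)C)C[C@@](C)(O)[C@@H]2CC[C@](C)(C=C)O2 | intermediate
19 | (3R)-1-[4-({[tert-butyl(dimethyl)silyl]oxy}methyl)-5-(triethylsilyl)furan-3-yl]-3-[(2S,5R)-5-ethenyl-5-methyloxolan-2-yl]-3-hydroxybutan-1-one | O=C(c1coc([Si](CC)(CC)CC)c1CO[Si](C)(C)C(C)(C)C)C[C@@](C)(O)[C@@H]2CC[C@](C)(C=C)O2 | intermediate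
20 | (3R)-1-[4-({[tert-butyl(dimethyl)silyl]oxy}methyl)-5-(triethylsilyl)furan-3-yl]-3-[(2S,5R)-5-ethenyl-5-methyloxolan-2-yl]-3-[(trimethylsilyl)oxy]butan-1-one | O=C(c1coc([Si](CC)(CC)CC)c1CO[Si](C)(C)C(C)(C)C)C[C@@](C)(O[Si](C)(C)C)[C@@H]2CC[C@](C)(C=C)O2 | intermediate
21 | (1S,3R)-1-[4-({[tert-butyl(dimethyl)silyl]oxy}methyl)-5-(triethylsilyl)furan-3-yl]-3-[(2S,5R)-5-ethenyl-5-methyloxolan-2-yl]-3-[(trimethylsilyl)oxy]butan-1-ol | O[C@H](c1coc([Si](CC)(CC)CC)c1CO[Si](C)(C)C(C)(C)C)C[C@@](C)(O[Si](C)(C)C)[C@@H]2CC[C@](C)(C=C)O2 | intermediate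
22 | triethylsilyl ether of 21 at the C8 oxygen, (1S,3R) configuration retained | CC[Si](CC)(CC)O[C@H](c1coc([Si](CC)(CC)CC)c1CO[Si](C)(C)C(C)(C)C)C[C@@](C)(O[Si](C)(C)C)[C@@H]2CC[C@](C)(C=C)O2 | intermediate
23 | C6,C12-endoperoxide of furan 22 (2,3,7-trioxabicyclo[2.2.1]hept-5-ene core) | CC[Si](CC)(CC)O[C@H](C1=C(CO[Si](C)(C)C(C)(C)C)C3([Si](CC)(CC)CC)OOC1O3)C[C@@](C)(O[Si](C)(C)C)[C@@H]2CC[C@](C)(C=C)O2 | intermediate
24 | ring-opened (Z)-enal triethylsilyl ester (C12 silyl ester, C6 aldehyde) formed from 23 by silyl shift | CC[Si](CC)(CC)O[C@H](/C(C=O)=C(\CO[Si](C)(C)C(C)(C)C)C(=O)O[Si](CC)(CC)CC)C[C@@](C)(O[Si](C)(C)C)[C@@H]2CC[C@](C)(C=C)O2 | intermediate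
25 | 4-{(1S,3R)-3-[(2S,5R)-5-ethenyl-5-methyloxolan-2-yl]-1-[(triethylsilyl)oxy]-3-[(trimethylsilyl)oxy]butyl}-3-({[tert-butyl(dimethyl)silyl]oxy}methyl)-5-hydroxyfuran-2(5H)-one (both C6 epimers) | CC[Si](CC)(CC)O[C@H](C1=C(CO[Si](C)(C)C(C)(C)C)C(=O)OC1O)C[C@@](C)(O[Si](C)(C)C)[C@@H]2CC[C@](C)(C=C)O2 | intermediate
26 | (2R,5S)-5-[(2R,4S)-4-{4-({[tert-butyl(dimethyl)silyl]oxy}methyl)-2-hydroxy-5-oxo-2,5-dihydrofuran-3-yl}-4-[(triethylsilyl)oxy]-2-[(trimethylsilyl)oxy]butan-2-yl]-2-methyloxolane-2-carbaldehyde (both C6 epimers) | CC[Si](CC)(CC)O[C@H](C1=C(CO[Si](C)(C)C(C)(C)C)C(=O)OC1O)C[C@@](C)(O[Si](C)(C)C)[C@@H]2CC[C@](C)(C=O)O2 | intermediate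
27 | C6-chloro analogue of 26 (5-chlorofuran-2(5H)-one, both C6 epimers) | CC[Si](CC)(CC)O[C@H](C1=C(CO[Si](C)(C)C(C)(C)C)C(=O)OC1Cl)C[C@@](C)(O[Si](C)(C)C)[C@@H]2CC[C@](C)(C=O)O2 | intermediate
28 | C6-triphenylphosphonium chloride derived from 27 | CC[Si](CC)(CC)O[C@H](C1=C(CO[Si](C)(C)C(C)(C)C)C(=O)OC1[P+](c3ccccc3)(c3ccccc3)c3ccccc3)C[C@@](C)(O[Si](C)(C)C)[C@@H]2CC[C@](C)(C=O)O2.[Cl-] | intermediate
29 | C6 phosphorus ylide of 28 (2-oxidofuran phosphonium zwitterion) | CC[Si](CC)(CC)O[C@H](C1=C(CO[Si](C)(C)C(C)(C)C)C(=O)O[C-]1[P+](c3ccccc3)(c3ccccc3)c3ccccc3)C[C@@](C)(O[Si](C)(C)C)[C@@H]2CC[C@](C)(C=O)O2 | intermediate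
30 | (1S,4R,5E,8S,10R)-13-[tert-butyl(dimethyl)silyloxy]-1,4-epoxy-8-(triethylsilyloxy)-10-(trimethylsilyloxy)germacra-5,7(11)-dien-12,6-olide | CC[Si](CC)(CC)O[C@H]1C[C@@](C)(O[Si](C)(C)C)[C@@H]2CC[C@](C)(/C=C3/OC(=O)C(CO[Si](C)(C)C(C)(C)C)=C31)O2 | intermediate
31 | (1S,4R,5E,8S,10R)-1,4-epoxy-8,10,13-trihydroxygermacra-5,7(11)-dien-12,6-olide | O[C@H]1C[C@@](C)(O)[C@@H]2CC[C@](C)(/C=C3/OC(=O)C(CO)=C31)O2 | intermediate
32 | (1S,4R,5E,8S,10R)-13-acetoxy-1,4-epoxy-8,10-dihydroxygermacra-5,7(11)-dien-12,6-olide | O[C@H]1C[C@@](C)(O)[C@@H]2CC[C@](C)(/C=C3/OC(=O)C(COC(C)=O)=C31)O2 | intermediate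
33 | CNP0516045.1, (1S,4R,5E,8S,10R)-13-acetoxy-1,4-epoxy-10-hydroxy-8-(2-methylprop-2-enoyloxy)germacra-5,7(11)-dien-12,6-olide | C=C(C)C(=O)O[C@H]1C[C@@](C)(O)[C@@H]2CC[C@](C)(/C=C3/OC(=O)C(COC(C)=O)=C31)O2 | target

## Summary

Total step count: 23.
Longest linear sequence: 20 steps (steps 4–9, then 10–23, from dimethyl furan-3,4-dicarboxylate); the linalool branch is 17 steps.

The three steps most likely to fail:

**Step 20 (ten-membered ring closure by intramolecular Wittig olefination).** A stabilised butenolide ylide must reach a neopentyl-type aldehyde across a medium ring, so oligomerisation or no reaction is possible. The fallback sets out from 26, which is converted into chloride 27 exactly as in step 20. Chloride 27 is then added slowly to SmI2 (2.2 equiv, THF, −78 °C, 0.002 M). The resulting samarium furanolate closes the ring by a Reformatsky-type vinylogous aldol addition of C6 to the C5 aldehyde and gives the macrocyclic C5-hydroxy butenolide F1 as a diastereomer mixture. Mesylation (MsCl, Et3N, CH2Cl2, 0 °C) gives the C5 mesylate F2, and 1,8-diazabicyclo[5.4.0]undec-7-ene then induces E1cB elimination across C5–C6. The route is rejoined at 30; both C5/C6 diastereomers converge because the ring allows only the 5E alkene.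

**Step 16 (CBS reduction setting C8).** The β-quaternary CH2 group may not be clearly "smaller" than the substituted furyl group, which would erode selectivity. The fallback sets out from 20 and uses unselective reduction (NaBH4, EtOH, 0 °C). This gives 21 together with its (8R)-alcohol epimer F3; the two are diastereomers and are separated by chromatography. F3 is re-oxidised to 20 with Dess–Martin periodinane and recycled, so the route is rejoined at 21 by separation and recycling instead of asymmetric induction.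

**Step 18 (silyl-directed photooxygenation of the furan).** The endoperoxide may fragment unselectively in this heavily silylated substrate. The fallback sets out from 22 and uses buffered peracid oxidation (AcOOH, NaOAc, CH2Cl2, 0 °C), which converts the 2-silylfuran regiospecifically into the C6-unsubstituted butenolide F4 with the carbonyl at the former silyl carbon. Soft enolisation (i-Pr3SiOTf, Et3N, CH2Cl2, 0 °C) gives the 2-(triisopropylsilyloxy)furan F5. Oxidation of F5 at C6 with dimethyldioxirane (acetone, −78 °C) delivers the hydroxybutenolide, and the route is rejoined at 25.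

Further compounds
F1 | step 20 | (1S,4R,8S,10R)-13-[tert-butyl(dimethyl)silyloxy]-1,4-epoxy-5-hydroxy-8-(triethylsilyloxy)-10-(trimethylsilyloxy)germacr-7(11)-en-12,6-olide (C5/C6 diastereomer mixture) | CC[Si](CC)(CC)O[C@H]1C[C@@](C)(O[Si](C)(C)C)[C@@H]2CC[C@](C)(C(O)C3OC(=O)C(CO[Si](C)(C)C(C)(C)C)=C31)O2
F2 | step 20 | C5 methanesulfonate of F1 | CC[Si](CC)(CC)O[C@H]1C[C@@](C)(O[Si](C)(C)C)[C@@H]2CC[C@](C)(C(OS(C)(=O)=O)C3OC(=O)C(CO[Si](C)(C)C(C)(C)C)=C31)O2
F3 | step 16 | (1R,3R)-1-[4-({[tert-butyl(dimethyl)silyl]oxy}methyl)-5-(triethylsilyl)furan-3-yl]-3-[(2S,5R)-5-ethenyl-5-methyloxolan-2-yl]-3-[(trimethylsilyl)oxy]butan-1-ol (8R epimer of 21) | O[C@@H](c1coc([Si](CC)(CC)CC)c1CO[Si](C)(C)C(C)(C)C)C[C@@](C)(O[Si](C)(C)C)[C@@H]2CC[C@](C)(C=C)O2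
F4 | step 18 | 4-{(1S,3R)-3-[(2S,5R)-5-ethenyl-5-methyloxolan-2-yl]-1-[(triethylsilyl)oxy]-3-[(trimethylsilyl)oxy]butyl}-3-({[tert-butyl(dimethyl)silyl]oxy}methyl)furan-2(5H)-one | CC[Si](CC)(CC)O[C@H](C1=C(CO[Si](C)(C)C(C)(C)C)C(=O)OC1)C[C@@](C)(O[Si](C)(C)C)[C@@H]2CC[C@](C)(C=C)O2
F5 | step 18 | 2-(triisopropylsilyloxy)furan derived from F4 (silyloxy group at C12) | CC[Si](CC)(CC)O[C@H](c1coc(O[Si](C(C)C)(C(C)C)C(C)C)c1CO[Si](C)(C)C(C)(C)C)C[C@@](C)(O[Si](C)(C)C)[C@@H]2CC[C@](C)(C=C)O2
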